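In a one-step world substrate and reagent would give intermediate and nothing else, at a rate proportional to c_substrate times c_reagent. If c_reagent is taken as its charge, the rate is pseudo-first-order in c_substrate, the one concentration that a feed controls.

| flask | substrate | reagent | remark | time |
|---|---|---|---|---|
| zeta | 0.20 M (fed, over 1.2 h) | 1.3 equiv | run made earlier |  |
| alpha | 0.20 M (fed, over 1.2 h) | 3 equiv | run made earlier |  |
| north-west | 0.20 M (fed, over 1.2 h) | 2.00 equiv |  | 10 h |
| north-east | 0.20 M (fed, over 3.0 h) | 2.00 equiv |  | 10 h |
| east | 0.20 M (fed, over 10 h) | 2.00 equiv |  | 10 h |
| north | 0.20 M (fed, over 30 h) | 2.00 equiv |  | 10 h |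

| run | time / h | intermediate / % | product / % |
|---|---|---|---|
| zeta | 0.667 | 2 | 0 |
| zeta | 2.00 | 4 | 0 |
| zeta | 4.00 | 5 | 13 |
| zeta | 6.00 | 7 | 15 |
| zeta | 8.00 | 10 | 12 |
| alpha | 0.667 | 0 | 1 |
| alpha | 2.00 | 8 | 7 |
| alpha | 4.00 | 15 | 21 |
| alpha | 6.00 | 20 | 19 |
| alpha | 8.00 | 28 | 26 |

(scatter of a reading: 2 percentage points)

1. amount of intermediate at the end, in percent of the substrate charged for north-west, north-east, east, north, in this order
2. how the row runs (falls all the way / hardly changes / falls, then rises / rises, then falls / rises all the way)

- the numbers in the tables scatter by 2 percentage points (one standard deviation)
- percentages count the whole charge, also what has not yet gone in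
- a reading or a percentage of product counts all its forms, free or not
- "hardly changes" means that all values lie within two and a half points (for a concentration: within two and a half percent of the largest)

The two runs allow a test of that order. At 8.00 h intermediate reads 10% with 1.3 equiv of reagent and 28% with 3 equiv, a ratio of 2.80 against 2.31 in equivalents, and with a scatter of 2 percentage points on each reading this pair does not part the two, so the reckoning here takes first order in reagent. The clock for the feed is then the charge-hour, the area under fed fraction against time: after the feed it is the time less half the dosing time, and during the feed it is the square of the time over twice the dosing time. Each run had 7.40 h of charge-hours at its last reading, so scaling both readings to 2.00 equiv and averaging gives a gain of intermediate per charge-hour of 0.0230 /h of the charge.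

Drawn against dosing time, the reckoned end amount starts at 21.6% for north-west and falls in a straight line, with a slope of 0.0115 /h of the charge, through 19.6% for north-east. The straight line ends where the dosing time reaches the 10 h allowed, which is the east flask, at 11.5%, and the slope carries smoothly over that point. Beyond it the feed is unfinished at the end, and the reckoned curve bends into a tail: the north flask has received a third of its charge, which makes 1.67 h of charge-hours and 3.84%.

The forecast, holding that “Feeding delays this by half the feed time”, gave 21%, 20%, 13% and 5%, a row that falls all the way and is not quite the one above. The flasks give 19.6%, 18.4%, 11.6% and 3.11%, and the row falls all the way.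

    substrate + product ⇌ idle adduct, settled at all times (K = 1.80 /M)
    substrate + reagent ⇌ intermediate (K = 2.30 /M, k = 0.230 /M/h)
    intermediate ⇌ product + released group (K = 0.0470 M, k = 0.970 /h)

The same gain serves the east flask at 5.00 h, still in its feed, where 1.25 h of charge-hours give 2.88% and the flask holds 3.39%. In the north flask, 1.67 h of charge-hours give 3.84% and the flask holds 3.11%. That low figure comes in part from the slow addition acting together with the time allowed: without the slow addition the north flask holds 20.3% at 10 h, and left to 100 h it holds 27.7%.

The numbers in the tables stem from a simulated flask on assumed constants; the scatter is artificial.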